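**Plan**
1. Retrosynthesis: the aryl ester C–O bond is cut first (jaeschkeanadiol + 4-acetoxybenzoyl chloride); the C6 methyl is traced back to CO2Me and the cis H-3a/O-4 pair to a C3a=C4 alkene (locants: azulene numbering of the target).
2. This exposes the enabling feature: in the seven-membered ring (C3a, C4, C5, C6, C7, C8, C8a) the C6=C7 alkene and the C3a–C4 unit flank the lone methylene C5, i.e. a cyclohepta-1,4-diene, the retron of a cis-divinylcyclopropane Cope rearrangement.
3. Cutting C8–C8a (the [3,3] bond) and C5–C6 (carbene addition) leaves a 2-vinyl-3-methylcyclopentene and the three-carbon vinylcarbenoid from methyl 2-diazobut-3-enoate.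
4. Forward: the five-membered ring is made first by ozonolysis/aldol ring contraction of (S)-terpinen-4-ol; the seven-membered ring is closed last by a one-pot rhodium-carbenoid cyclopropanation and strain-releasing Cope rearrangement.
5. Stereochemistry: C3 comes from terpinen-4-ol; quaternary C8a from catalyst-controlled cyclopropanation relayed through the boat Cope transition state; C3a and C4 from one syn hydroboration.

Key step: step 6

Assumption: (S)-terpinen-4-ol is bought enantiopure; its carbinol C–O bond is never broken, so it fixes the absolute configuration of the target.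

**Step 1**
Reactants: 1 (S)-terpinen-4-ol
Product: 2 triethyl{[(1S)-4-methyl-1-(propan-2-yl)cyclohex-3-en-1-yl]oxy}silane
Conditions: Et3SiOTf, 2,6-lutidine, CH2Cl2, 0 °C → rt
Reagents that add atoms: triethylsilyl trifluoromethanesulfonate, CC[Si](CC)(CC)OS(=O)(=O)C(F)(F)F
Why: Silyl triflate/lutidine silylation is the standard way to cap a hindered tertiary alcohol, which must be masked against O–H insertion in step 6 and adds bulk to one face for step 7.

**Step 2**
Reactants: 2 triethyl{[(1S)-4-methyl-1-(propan-2-yl)cyclohex-3-en-1-yl]oxy}silane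
Product: 4 (3S)-6-oxo-3-(propan-2-yl)-3-[(triethylsilyl)oxy]heptanal, via ozonide 3 (not isolated)
Conditions: O3, CH2Cl2, −78 °C; then PPh3, −78 °C → rt
Reagents that add atoms: ozone, [O-][O+]=O
Why: Ozonolysis with reductive work-up cleaves the only alkene to the keto aldehyde without touching the silyl ether or the stereocentre.

**Step 3**
Reactants: 4 (3S)-6-oxo-3-(propan-2-yl)-3-[(triethylsilyl)oxy]heptanal
Product: 5 (5R)-2-methyl-5-(propan-2-yl)-5-[(triethylsilyl)oxy]cyclopent-1-ene-1-carbaldehyde
Conditions: piperidine (0.3 equiv.), AcOH (0.3 equiv.), benzene, rt → 60 °C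
Reagents that add atoms: none
Why: Enamine-mediated intramolecular aldol condensation, in which the aldehyde α-carbon attacks the methyl ketone (the known regiochemistry for 6-oxoheptanals under piperidinium acetate), should give the tetrasubstituted enal with the carbinol carbon next to the formyl-bearing carbon.

**Step 4**
Reactants: 5 (5R)-2-methyl-5-(propan-2-yl)-5-[(triethylsilyl)oxy]cyclopent-1-ene-1-carbaldehyde
Product: 6 {[(1R)-2-ethenyl-3-methyl-1-(propan-2-yl)cyclopent-2-en-1-yl]oxy}triethylsilane
Conditions: Ph3PCH3Br, KOt-Bu, THF, 0 °C → rt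
Reagents that add atoms: methyltriphenylphosphonium bromide, C[P+](c1ccccc1)(c1ccccc1)c1ccccc1.[Br-]
Why: Wittig methylenation of the aldehyde gives the 1,3-diene whose vinyl group is the only unhindered alkene.

**Step 5**
Reactants: 7 methyl but-3-enoate
Product: 8 methyl 2-diazobut-3-enoate
Conditions: 4-acetamidobenzenesulfonyl azide, DBU, MeCN, 0 °C; extracted into pentane and used at once
Reagents that add atoms: 4-acetamidobenzenesulfonyl azide, CC(=O)Nc1ccc(cc1)S(=O)(=O)N=[N+]=[N-]
Why: Regitz diazo transfer to the doubly activated (allylic, α to ester) methylene gives the vinyldiazoacetate, which is used fresh because it cyclises to a pyrazole on standing.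

**Step 6**
Reactants: 6 {[(1R)-2-ethenyl-3-methyl-1-(propan-2-yl)cyclopent-2-en-1-yl]oxy}triethylsilane; 8 methyl 2-diazobut-3-enoate
Product: 10 methyl (3R,8aR)-8a-methyl-3-(propan-2-yl)-3-[(triethylsilyl)oxy]-1,2,3,5,8,8a-hexahydroazulene-6-carboxylate, via cis-divinylcyclopropane 9 (not isolated)
Conditions: Rh2(S-DOSP)4 [dirhodium tetrakis((S)-N-(4-dodecylbenzenesulfonyl)prolinate)] (1 mol %), hexanes, −40 °C → rt, slow addition of 8 (2 equiv.); then solvent exchange to toluene, 110 °C
Reagents that add atoms: none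
Why: The divalent-rhodium carbenoid formed from 8 by loss of N2 adds to the monosubstituted vinyl group of 6 with its vinyl donor cis to the cyclopentenyl group, so that 9 is a cis-1,2-divinylcyclopropane; on heating, 9 undergoes a [3,3]-sigmatropic (Cope) shift in which the C8–C8a bond forms and the strained C4–C6 cyclopropane bond breaks. The closest known reaction type is the tandem vinyldiazoacetate cyclopropanation/divinylcyclopropane rearrangement (formal [4+3] cycloaddition) of 1-vinylcycloalkenes, including divinylcyclopropane rearrangements that build an angular-methyl quaternary carbon from a 2-methylcycloalkenyl terminus. The seven-membered ring closes in a concerted pericyclic mode through the obligatory boat transition state with both alkenes endo over the three-membered ring, which delivers the cis ring alkenes C3a=C4 and C6=C7 directly. The only surviving new stereocentre, C8a, is controlled by the (1S,2S) configuration of the cyclopropane and hence by the catalyst: in the boat this configuration places C8 under the cyclopentene face anti to the silyloxy group, giving 8aR, while the two cyclopropane stereocentres become sp2. The step needs chemoselectivity for the vinyl group, cis diastereoselectivity and enantioface control, secured respectively by the inertness of the tetrasubstituted ring alkene, the intrinsic preference of donor/acceptor carbenoids and the prolinate catalyst (S series chosen from the accepted facial model), with the remote C3 centre expected to interfere little. The methyl group on the ring-alkene terminus points into the boat, so the rearrangement should need the heating in toluene and not proceed at room temperature.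

**Step 7**
Reactants: 10 methyl (3R,8aR)-8a-methyl-3-(propan-2-yl)-3-[(triethylsilyl)oxy]-1,2,3,5,8,8a-hexahydroazulene-6-carboxylate
Product: 12 methyl (3R,3aS,4S,8aR)-4-hydroxy-8a-methyl-3-(propan-2-yl)-3-[(triethylsilyl)oxy]-1,2,3,3a,4,5,8,8a-octahydroazulene-6-carboxylate, via alkylborane 11 (not isolated)
Conditions: BH3·SMe2 (1.3 equiv.), THF, 0 °C → rt; then 30% H2O2, 3 M aq. NaOAc, 0 °C → rt
Reagents that add atoms: hydrogen peroxide, OO
Why: Hydroboration–oxidation of the electron-rich C3a=C4 alkene (the enoate alkene is deactivated) puts boron on the less substituted C4 and H on C3a in a syn addition that is expected to occur on the face opposite the angular methyl and the allylic OSiEt3 group, setting H-3a trans to the 8a-methyl and O-4 cis to H-3a in one operation.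

**Step 8**
Reactants: 12 methyl (3R,3aS,4S,8aR)-4-hydroxy-8a-methyl-3-(propan-2-yl)-3-[(triethylsilyl)oxy]-1,2,3,3a,4,5,8,8a-octahydroazulene-6-carboxylate
Product: 14 (3R,3aS,4S,8aR)-6-(hydroxymethyl)-8a-methyl-3-(propan-2-yl)-1,2,3,3a,4,5,8,8a-octahydroazulene-3,4-diol, via silyl-protected diol 13 (not isolated)
Conditions: i-Bu2AlH (4 equiv.), CH2Cl2, −78 → 0 °C; then 1 M aq. HCl, THF, 0 °C → rt
Reagents that add atoms: none
Why: i-Bu2AlH reduces the conjugated ester to the allylic alcohol by 1,2-reduction, and the acidic aqueous work-up that dissolves the aluminium salts also hydrolyses the acid-labile triethylsilyl ether.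

**Step 9**
Reactants: 14 (3R,3aS,4S,8aR)-6-(hydroxymethyl)-8a-methyl-3-(propan-2-yl)-1,2,3,3a,4,5,8,8a-octahydroazulene-3,4-diol
Product: 16 jaeschkeanadiol, (3R,3aS,4S,8aR)-6,8a-dimethyl-3-(propan-2-yl)-1,2,3,3a,4,5,8,8a-octahydroazulene-3,4-diol, via allylic sulfate 15 (not isolated)
Conditions: SO3·pyridine (1.1 equiv.), THF, 0 °C; then LiAlH4 (excess), THF, 0 °C → rt
Reagents that add atoms: none
Why: Sulfate-ester/hydride deoxygenation: the unhindered primary allylic hydroxyl is sulfated in preference to the neopentyl-like secondary and the tertiary hydroxyl, and LiAlH4 displaces the primary allylic sulfate directly (SN2), giving the C6 methyl without moving the double bond.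

**Step 10**
Reactants: 16 jaeschkeanadiol; 17 4-acetoxybenzoyl chloride
Product: 18 (3R,3aS,4S,8aR)-3-hydroxy-6,8a-dimethyl-3-(propan-2-yl)-1,2,3,3a,4,5,8,8a-octahydroazulen-4-yl 4-(acetyloxy)benzoate
Conditions: pyridine, DMAP (0.2 equiv.), CH2Cl2, 0 °C → rt
Reagents that add atoms: none
Why: DMAP-catalysed acylation takes place at the secondary C4 hydroxyl only, because the tertiary C3 hydroxyl is too hindered to acylate, while the phenol stays masked as its acetate.

**Step 11**
Reactants: 18 (3R,3aS,4S,8aR)-3-hydroxy-6,8a-dimethyl-3-(propan-2-yl)-1,2,3,3a,4,5,8,8a-octahydroazulen-4-yl 4-(acetyloxy)benzoate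
Product: 19 ferutinine
Conditions: pyrrolidine (3 equiv.), CH2Cl2, 0 °C → rt
Reagents that add atoms: none
Why: Aminolysis cleaves the activated phenyl acetate far faster than the hindered secondary benzoate, which is further deactivated once the phenol is free.

**Compound list**
1 | (S)-terpinen-4-ol, (1S)-4-methyl-1-(propan-2-yl)cyclohex-3-en-1-ol | CC1=CC[C@](O)(C(C)C)CC1 | starting material
2 | triethyl{[(1S)-4-methyl-1-(propan-2-yl)cyclohex-3-en-1-yl]oxy}silane | CC1=CC[C@](O[Si](CC)(CC)CC)(C(C)C)CC1 | intermediate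
3 | ozonide (1,2,4-trioxolane) of 2, mixture of epimers at the two acetal carbons | CC12CC[C@@](O[Si](CC)(CC)CC)(C(C)C)CC(OO1)O2 | intermediate (not isolated)
4 | (3S)-6-oxo-3-(propan-2-yl)-3-[(triethylsilyl)oxy]heptanal | CC(=O)CC[C@@](O[Si](CC)(CC)CC)(C(C)C)CC=O | intermediate
5 | (5R)-2-methyl-5-(propan-2-yl)-5-[(triethylsilyl)oxy]cyclopent-1-ene-1-carbaldehyde | CC1=C(C=O)[C@](O[Si](CC)(CC)CC)(C(C)C)CC1 | intermediate
6 | {[(1R)-2-ethenyl-3-methyl-1-(propan-2-yl)cyclopent-2-en-1-yl]oxy}triethylsilane | CC1=C(C=C)[C@](O[Si](CC)(CC)CC)(C(C)C)CC1 | intermediate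
7 | methyl but-3-enoate | C=CCC(=O)OC | starting material
8 | methyl 2-diazobut-3-enoate | C=CC(=[N+]=[N-])C(=O)OC | intermediate
9 | methyl (1S,2S)-1-ethenyl-2-{(5R)-2-methyl-5-(propan-2-yl)-5-[(triethylsilyl)oxy]cyclopent-1-en-1-yl}cyclopropane-1-carboxylate (vinyl cis to cyclopentenyl) | COC(=O)[C@]1(C=C)C[C@H]1C2=C(C)CC[C@@]2(O[Si](CC)(CC)CC)C(C)C | intermediate (not isolated)
10 | methyl (3R,8aR)-8a-methyl-3-(propan-2-yl)-3-[(triethylsilyl)oxy]-1,2,3,5,8,8a-hexahydroazulene-6-carboxylate | COC(=O)C1=CC[C@@]2(C)CC[C@@](O[Si](CC)(CC)CC)(C(C)C)C2=CC1 | intermediate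
11 | C4-alkylborane from 10 (BH2 on C4 cis to H-3a, H-3a trans to the 8a-methyl) | COC(=O)C1=CC[C@@]2(C)CC[C@@](O[Si](CC)(CC)CC)(C(C)C)[C@@H]2[C@@H](B)C1 | intermediate (not isolated)
12 | methyl (3R,3aS,4S,8aR)-4-hydroxy-8a-methyl-3-(propan-2-yl)-3-[(triethylsilyl)oxy]-1,2,3,3a,4,5,8,8a-octahydroazulene-6-carboxylate | COC(=O)C1=CC[C@@]2(C)CC[C@@](O[Si](CC)(CC)CC)(C(C)C)[C@@H]2[C@@H](O)C1 | intermediate
13 | (3R,3aS,4S,8aR)-6-(hydroxymethyl)-8a-methyl-3-(propan-2-yl)-3-[(triethylsilyl)oxy]-1,2,3,3a,4,5,8,8a-octahydroazulen-4-ol | OCC1=CC[C@@]2(C)CC[C@@](O[Si](CC)(CC)CC)(C(C)C)[C@@H]2[C@@H](O)C1 | intermediate (not isolated)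
14 | (3R,3aS,4S,8aR)-6-(hydroxymethyl)-8a-methyl-3-(propan-2-yl)-1,2,3,3a,4,5,8,8a-octahydroazulene-3,4-diol | OCC1=CC[C@@]2(C)CC[C@@](O)(C(C)C)[C@@H]2[C@@H](O)C1 | intermediate
15 | pyridinium sulfate monoester of the primary allylic hydroxyl of 14 | [O-]S(=O)(=O)OCC1=CC[C@@]2(C)CC[C@@](O)(C(C)C)[C@@H]2[C@@H](O)C1.c1cc[nH+]cc1 | intermediate (not isolated)
16 | jaeschkeanadiol, (3R,3aS,4S,8aR)-6,8a-dimethyl-3-(propan-2-yl)-1,2,3,3a,4,5,8,8a-octahydroazulene-3,4-diol | CC1=CC[C@@]2(C)CC[C@@](O)(C(C)C)[C@@H]2[C@@H](O)C1 | intermediate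
17 | 4-acetoxybenzoyl chloride | CC(=O)Oc1ccc(cc1)C(Cl)=O | starting material
18 | (3R,3aS,4S,8aR)-3-hydroxy-6,8a-dimethyl-3-(propan-2-yl)-1,2,3,3a,4,5,8,8a-octahydroazulen-4-yl 4-(acetyloxy)benzoate | CC1=CC[C@@]2(C)CC[C@@](O)(C(C)C)[C@@H]2[C@@H](OC(=O)c2ccc(OC(C)=O)cc2)C1 | intermediate
19 | ferutinine, (3R,3aS,4S,8aR)-3-hydroxy-6,8a-dimethyl-3-(propan-2-yl)-1,2,3,3a,4,5,8,8a-octahydroazulen-4-yl 4-hydroxybenzoate | CC1=CC[C@@]2(C)CC[C@@](O)(C(C)C)[C@@H]2[C@@H](OC(=O)c2ccc(O)cc2)C1 | target

Total step count: 11. Longest linear sequence: 10 steps (steps 1–4 and 6–11; step 5 is a one-step side branch).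

**Steps most likely to fail**

Step 6. The catalyst may fail to impose its facial preference on the vinyl group (mismatch with the resident C3 centre, or the assumed sense of induction being reversed for this diene), or the cyclopropane may epimerise by thermal ring opening before rearranging; either would erode the configuration at C8a. The Cope shift may also stall because the ring methyl points into the boat. Fallback, from enal 5 back to 16, closing the ring by metathesis instead. Allylmagnesium bromide adds 1,2 to 5 to give the dienol 1-{(5R)-2-methyl-5-(propan-2-yl)-5-[(triethylsilyl)oxy]cyclopent-1-en-1-yl}but-3-en-1-ol F1. Anionic oxy-Cope rearrangement (KH, 18-crown-6, THF) moves the allyl group to the methyl-bearing ring carbon and, after protonation and base equilibration of the formyl-bearing carbon, should give the quaternary aldehyde 2-allyl-2-methyl-5-(propan-2-yl)-5-[(triethylsilyl)oxy]cyclopentane-1-carbaldehyde F2. 2-Methylallylmagnesium chloride then gives the homoallylic alcohol F3. Ring-closing metathesis with the second-generation Grubbs catalyst, (H2IMes)(PCy3)Cl2Ru=CHPh, closes the seven-membered ring at C6=C7 to the 3-O-triethylsilyl ether of jaeschkeanadiol F4, and Bu4NF gives 16.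

Step 7. Borane may add from the face carrying the angular methyl, because the opposite face is encumbered by the isopropyl group and the fold of the seven-membered ring; this would give the cis-fused 3a,4-diepimer. Slow attack at the hindered alkene could also let enoate reduction compete. Fallback, from 10 back to 14, using the tertiary hydroxyl as a directing group. Bu4NF frees the allylic alcohol methyl (3R,8aR)-3-hydroxy-8a-methyl-3-(propan-2-yl)-1,2,3,5,8,8a-hexahydroazulene-6-carboxylate F5. VO(acac)2/t-BuOOH epoxidises C3a=C4 syn to the hydroxyl, giving the epoxy alcohol F6. Cp2TiCl (trivalent titanium, from Cp2TiCl2 and Zn) with 1,4-cyclohexadiene opens the epoxide by homolysis of the C3a–O bond and should deliver hydrogen to the tertiary radical anti to the neighbouring titanoxy group, giving the C4-epimeric diol ester F7 with H-3a trans to the 8a-methyl. Dess–Martin periodinane (NaHCO3) gives the 4-ketone F8, used without delay. Evans–Saksena reduction with Me4NBH(OAc)3 (AcOH/MeCN, −20 °C) delivers hydride internally from the C3 hydroxyl, giving the anti-1,3-diol methyl (3R,3aS,4S,8aR)-3,4-dihydroxy-8a-methyl-3-(propan-2-yl)-1,2,3,3a,4,5,8,8a-octahydroazulene-6-carboxylate F9, and i-Bu2AlH reduces it to 14.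

Step 9. Sulfation may spread to the secondary hydroxyl, or hydride may be delivered with allylic transposition (SN2′) to give the exocyclic methylene isomer. Fallback, from 14 back to 16, through a π-allyl complex instead of direct displacement. Selective acetylation of the primary hydroxyl (Ac2O, 2,4,6-collidine, CH2Cl2, −20 °C) gives the allylic acetate [(3R,3aS,4S,8aR)-3,4-dihydroxy-8a-methyl-3-(propan-2-yl)-1,2,3,3a,4,5,8,8a-octahydroazulen-6-yl]methyl acetate F10. Pd(PPh3)4 (zerovalent palladium) with LiBHEt3 in THF then reduces the π-allyl palladium intermediate by hydride attack at the less hindered primary terminus, which should keep the trisubstituted ring alkene and give 16.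

**Further compounds**
F1 | step 6 | 1-{(5R)-2-methyl-5-(propan-2-yl)-5-[(triethylsilyl)oxy]cyclopent-1-en-1-yl}but-3-en-1-ol (carbinol epimers) | C=CCC(O)C1=C(C)CC[C@@]1(O[Si](CC)(CC)CC)C(C)C
F2 | step 6 | 2-allyl-2-methyl-5-(propan-2-yl)-5-[(triethylsilyl)oxy]cyclopentane-1-carbaldehyde (formyl cis to the 2-methyl and to the silyloxy group) | C=CC[C@@]1(C)CC[C@@](O[Si](CC)(CC)CC)(C(C)C)[C@@H]1C=O
F3 | step 6 | 3-methyl-1-{2-allyl-2-methyl-5-(propan-2-yl)-5-[(triethylsilyl)oxy]cyclopentyl}but-3-en-1-ol (configuration as in the target) | C=CC[C@@]1(C)CC[C@@](O[Si](CC)(CC)CC)(C(C)C)[C@@H]1[C@@H](O)CC(C)=C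
F4 | step 6 | (3R,3aS,4S,8aR)-6,8a-dimethyl-3-(propan-2-yl)-3-[(triethylsilyl)oxy]-1,2,3,3a,4,5,8,8a-octahydroazulen-4-ol | CC1=CC[C@@]2(C)CC[C@@](O[Si](CC)(CC)CC)(C(C)C)[C@@H]2[C@@H](O)C1
F5 | step 7 | methyl (3R,8aR)-3-hydroxy-8a-methyl-3-(propan-2-yl)-1,2,3,5,8,8a-hexahydroazulene-6-carboxylate | COC(=O)C1=CC[C@@]2(C)CC[C@@](O)(C(C)C)C2=CC1
F6 | step 7 | 3a,4-epoxide of F5 with the epoxide oxygen cis to the C3 hydroxyl and the 8a-methyl | COC(=O)C1=CC[C@@]2(C)CC[C@@](O)(C(C)C)[C@]23O[C@@H]3C1
F7 | step 7 | methyl (3R,3aS,4R,8aR)-3,4-dihydroxy-8a-methyl-3-(propan-2-yl)-1,2,3,3a,4,5,8,8a-octahydroazulene-6-carboxylate (C4 epimer) | COC(=O)C1=CC[C@@]2(C)CC[C@@](O)(C(C)C)[C@@H]2[C@H](O)C1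
F8 | step 7 | methyl 3-hydroxy-8a-methyl-4-oxo-3-(propan-2-yl)-1,2,3,3a,4,5,8,8a-octahydroazulene-6-carboxylate (H-3a trans to the 8a-methyl) | COC(=O)C1=CC[C@@]2(C)CC[C@@](O)(C(C)C)[C@@H]2C(=O)C1
F9 | step 7 | methyl (3R,3aS,4S,8aR)-3,4-dihydroxy-8a-methyl-3-(propan-2-yl)-1,2,3,3a,4,5,8,8a-octahydroazulene-6-carboxylate | COC(=O)C1=CC[C@@]2(C)CC[C@@](O)(C(C)C)[C@@H]2[C@@H](O)C1
F10 | step 9 | [(3R,3aS,4S,8aR)-3,4-dihydroxy-8a-methyl-3-(propan-2-yl)-1,2,3,3a,4,5,8,8a-octahydroazulen-6-yl]methyl acetate | CC(=O)OCC1=CC[C@@]2(C)CC[C@@](O)(C(C)C)[C@@H]2[C@@H](O)C1
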